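The strategy rests on the pyran ring of the chroman (O1, C2 with two methyls, C3 carbinol, C4, fused to the benzene ring at C4a/C8a): C4=C4a–C8a=O1 is a latent o-quinone methide, and C3–C2(Me)2 is an isobutenyl unit in which boron on C3 stands for the C3 oxygen.
Key disconnection: C4–C3 and O1–C2, by a phosphoric acid-catalysed asymmetric inverse-demand hetero-Diels–Alder reaction of the o-quinone methide (from an o-hydroxybenzyl alcohol) with isobutenyl pinacol boronate; C3–B is then oxidised to C3–OH with retention.
The C8 acyl bond is cut to a C8 aryllithium (from a C8 bromide) and the Weinreb amide of 3-phenylpropanoic acid; the bromine is installed before the key step, where it blocks the only nucleophilic ring carbon of the quinone methide and of the cycloadduct.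
The o-hydroxybenzyl alcohol comes from 2-methylresorcinol by bis-MOM protection, C–H borylation/oxidation at C5, ortho-formylation, bromination and reduction; MOM ethers have no aromatic C–H for the borylation, tolerate the aryllithium and leave under mild acid.
Ring order: the benzene ring is bought; the pyran ring is the only ring made, in the key step.

Key step: step 6

Remark: chroman means 3,4-dihydro-2H-chromene, numbered O1, C2, C3, C4, C4a, C5–C8, C8a; the target is (3S).
Remark: the sense of induction of the phosphoric acid cannot be predicted for this dienophile; it is to be established by the first assay of the alcohol from step 7.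

Step 1
Reactants: 1 2-methylbenzene-1,3-diol (2-methylresorcinol)
Product: 2 1,3-bis(methoxymethoxy)-2-methylbenzene
Conditions: NaH (2.4 equiv), MOMCl (2.4 equiv), DMF, 0 °C to rt
Reagents that add atoms: chloromethyl methyl ether (MOMCl), COCCl
Why: Williamson-type O-alkylation of the bis-phenoxide by the hard α-chloro ether gives the bis-acetal, a protecting group that has no aromatic C–H bonds.

Step 2
Reactants: 2 1,3-bis(methoxymethoxy)-2-methylbenzene
Product: 4 3,5-bis(methoxymethoxy)-4-methylphenol, via aryl pinacol boronate 3 (not isolated)
Conditions: [Ir(OMe)(cod)]2 (1.5 mol %), 4,4'-di-tert-butyl-2,2'-bipyridine (3 mol %), B2pin2 (0.7 equiv), THF, 80 °C; then NaBO3·4H2O, THF/H2O, rt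
Reagents that add atoms: sodium perborate tetrahydrate, [Na+].[O-]OB=O; bis(pinacolato)diboron, CC1(C)OB(OC1(C)C)B1OC(C)(C)C(C)(C)O1 (boron group of intermediate 3 only)
Why: Iridium-catalysed aromatic C–H borylation is governed by sterics and takes the one C–H with no ortho substituent (C5, para to the methyl), and oxidation of the aryl boronate in the same flask gives the symmetric phenol.

Step 3
Reactants: 4 3,5-bis(methoxymethoxy)-4-methylphenol
Product: 5 2-hydroxy-4,6-bis(methoxymethoxy)-5-methylbenzaldehyde
Conditions: MgCl2 (2 equiv), Et3N (4 equiv), (CH2O)n (6 equiv), MeCN, reflux; aq NH4Cl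
Reagents that add atoms: paraformaldehyde (formaldehyde), C=O
Why: Magnesium-mediated ortho-formylation of a phenol (Casnati–Skattebøl reaction), in which the magnesium phenoxide delivers formaldehyde to the ortho carbon and a second formaldehyde oxidises the hydroxymethyl intermediate by hydride transfer; the two ortho positions of 4 are equivalent, so one aldehyde should result, and the basic medium leaves the acetals alone.

Step 4
Reactants: 5 2-hydroxy-4,6-bis(methoxymethoxy)-5-methylbenzaldehyde
Product: 6 3-bromo-2-hydroxy-4,6-bis(methoxymethoxy)-5-methylbenzaldehyde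
Conditions: NBS (1.05 equiv), MeCN, 0 °C, dark
Reagents that add atoms: N-bromosuccinimide, O=C1CCC(=O)N1Br
Why: Electrophilic aromatic bromination at the only ring C–H left, ortho to the free hydroxyl and ortho/para to the acetal oxygens; the bromine later blocks C8 in the key step and is the handle for the acyl group.

Step 5
Reactants: 6 3-bromo-2-hydroxy-4,6-bis(methoxymethoxy)-5-methylbenzaldehyde
Product: 7 2-bromo-6-(hydroxymethyl)-3,5-bis(methoxymethoxy)-4-methylphenol
Conditions: NaBH4 (1 equiv), THF/MeOH, −10 to 0 °C; pH 7 buffer; used at once
Reagents that add atoms: none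
Why: Borohydride reduction of the aldehyde to the primary benzylic alcohol; low temperature and neutral work-up keep the electron-rich o-hydroxybenzyl alcohol from ionising, and the aryl bromide and acetals are inert.

Step 6
Reactants: 7 2-bromo-6-(hydroxymethyl)-3,5-bis(methoxymethoxy)-4-methylphenol; 8 4,4,5,5-tetramethyl-2-(2-methylprop-1-enyl)-1,3,2-dioxaborolane
Product: 10 (3S)-8-bromo-5,7-bis(methoxymethoxy)-2,2,6-trimethyl-3-(4,4,5,5-tetramethyl-1,3,2-dioxaborolan-2-yl)chroman, via o-quinone methide 9 (not isolated)
Conditions: 3,3'-bis(2,4,6-triisopropylphenyl)-1,1'-binaphthyl-2,2'-diyl hydrogen phosphate (10 mol %, whichever enantiomer gives the (3S) series), 8 (5 equiv), 5 Å molecular sieves, toluene, 0 °C to rt, slow addition of 7; then Et3N, filtration through Et3N-deactivated silica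
Reagents that add atoms: none
Why: Proposed new method: the chiral phosphoric acid dehydrates 7 (its benzylic cation is stabilised by the ortho hydroxyl and the ortho and para acetal oxygens) to the o-quinone methide 9, which stays hydrogen-bonded to the catalyst; the boron-bearing CH of 8 attacks the methide carbon (C4–C3) while charge builds on the dimethyl-substituted carbon, stabilised by the two methyls and the adjacent C–B bond, and the quinone methide oxygen captures it (O1–C2). The closest known reactions are phosphoric acid-catalysed [4+2] cycloadditions of o-quinone methides from o-hydroxybenzyl alcohols with styrenes and enol ethers, and thermal cycloadditions of phloroglucinol-type o-quinone methides with trisubstituted alkenes; an alkenylboronate dienophile on an unsubstituted methide carbon is not among them. The pyran ring closes by intermolecular inverse-demand hetero-[4+2] cycloaddition, asynchronous, and in the stepwise limit by six-membered oxygen capture of the tertiary cation. The only new stereocenter, C3, is set by which face of the alkene CH reaches the catalyst-bound quinone methide; control is expected from the catalyst pocket, with the P–OH on the quinone methide oxygen and the phosphoryl oxygen on boron or a pinacol oxygen as second contact, and this is the unproven element. The step needs regioselectivity (oxygen on the CMe2 carbon), secured by the gem-dimethyl and boron substitution of 8, and chemoselectivity against self-condensation of 9, secured by the C8 bromine on the only nucleophilic ring carbon, by excess 8 and by slow addition of 7.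

Step 7
Reactants: 10 (3S)-8-bromo-5,7-bis(methoxymethoxy)-2,2,6-trimethyl-3-(4,4,5,5-tetramethyl-1,3,2-dioxaborolan-2-yl)chroman
Product: 11 (3S)-8-bromo-5,7-bis(methoxymethoxy)-2,2,6-trimethylchroman-3-ol
Conditions: NaBO3·4H2O (5 equiv), THF/H2O (1:1), rt
Reagents that add atoms: sodium perborate tetrahydrate, [Na+].[O-]OB=O
Why: Perborate oxidation of the secondary alkyl boronate proceeds by 1,2-shift of C3 from boron to oxygen with retention, so the (3S)-boronate should give the (3S)-alcohol (the descriptor stays S although the priorities change), and the mild reagent leaves the bromide and acetals untouched.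

Step 8
Reactants: 12 3-phenylpropanoyl chloride
Product: 13 N-methoxy-N-methyl-3-phenylpropanamide
Conditions: MeNHOMe·HCl (1.1 equiv), K2CO3 (2.2 equiv), EtOAc/H2O, 0 °C to rt
Reagents that add atoms: N,O-dimethylhydroxylamine hydrochloride, CNOC.Cl
Why: Schotten–Baumann N-acylation of N,O-dimethylhydroxylamine by the acid chloride gives the Weinreb amide.

Step 9
Reactants: 11 (3S)-8-bromo-5,7-bis(methoxymethoxy)-2,2,6-trimethylchroman-3-ol; 13 N-methoxy-N-methyl-3-phenylpropanamide
Product: 15 1-[(3S)-3-hydroxy-5,7-bis(methoxymethoxy)-2,2,6-trimethylchroman-8-yl]-3-phenylpropan-1-one, via dilithiated chromanolate 14 (not isolated)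
Conditions: n-BuLi (2.2 equiv), THF, −78 °C; then 13 (1.5 equiv), −78 to −20 °C; aq NH4Cl
Reagents that add atoms: n-butyllithium, [Li]CCCC (lithium of intermediate 14 only)
Why: Weinreb ketone synthesis in which the first equivalent of n-BuLi forms the C3 lithium alkoxide and the second exchanges bromine for lithium at C8 (the aryllithium is held by the flanking MOM and ring oxygens); the chelated tetrahedral adduct with 13 collapses to the ketone only on work-up, so no over-addition occurs and C3 is not touched.

Step 10
Reactants: 15 1-[(3S)-3-hydroxy-5,7-bis(methoxymethoxy)-2,2,6-trimethylchroman-8-yl]-3-phenylpropan-1-one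
Product: 16 1-[(3S)-3,5,7-trihydroxy-2,2,6-trimethylchroman-8-yl]-3-phenylpropan-1-one (the target)
Conditions: HCl (1.25 M in MeOH), 40 °C
Reagents that add atoms: none
Why: Acid-catalysed acetal exchange with methanol removes both aryl MOM groups as dimethoxymethane; the tertiary alkyl aryl ether of the pyran ring, the secondary alcohol and the ketone are stable to dilute methanolic HCl at this temperature, and C3, a non-enolisable carbinol carbon, keeps its configuration.

Compound list
1 | 2-methylbenzene-1,3-diol | Cc1c(O)cccc1O | starting material
2 | 1,3-bis(methoxymethoxy)-2-methylbenzene | COCOc1cccc(OCOC)c1C | intermediate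
3 | 2-[3,5-bis(methoxymethoxy)-4-methylphenyl]-4,4,5,5-tetramethyl-1,3,2-dioxaborolane | COCOc1cc(B2OC(C)(C)C(C)(C)O2)cc(OCOC)c1C | intermediate
4 | 3,5-bis(methoxymethoxy)-4-methylphenol | COCOc1cc(O)cc(OCOC)c1C | intermediate
5 | 2-hydroxy-4,6-bis(methoxymethoxy)-5-methylbenzaldehyde | COCOc1cc(O)c(C=O)c(OCOC)c1C | intermediate
6 | 3-bromo-2-hydroxy-4,6-bis(methoxymethoxy)-5-methylbenzaldehyde | COCOc1c(Br)c(O)c(C=O)c(OCOC)c1C | intermediate
7 | 2-bromo-6-(hydroxymethyl)-3,5-bis(methoxymethoxy)-4-methylphenol | COCOc1c(Br)c(O)c(CO)c(OCOC)c1C | intermediate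
8 | 4,4,5,5-tetramethyl-2-(2-methylprop-1-enyl)-1,3,2-dioxaborolane | CC(C)=CB1OC(C)(C)C(C)(C)O1 | starting material
9 | 2-bromo-3,5-bis(methoxymethoxy)-4-methyl-6-methylidenecyclohexa-2,4-dien-1-one | C=C1C(=O)C(Br)=C(OCOC)C(C)=C1OCOC | intermediate
10 | (3S)-8-bromo-5,7-bis(methoxymethoxy)-2,2,6-trimethyl-3-(4,4,5,5-tetramethyl-1,3,2-dioxaborolan-2-yl)chroman | Cc1c(OCOC)c2c(c(Br)c1OCOC)OC(C)(C)[C@@H](B1OC(C)(C)C(C)(C)O1)C2 | intermediate
11 | (3S)-8-bromo-5,7-bis(methoxymethoxy)-2,2,6-trimethylchroman-3-ol | Cc1c(OCOC)c2c(c(Br)c1OCOC)OC(C)(C)[C@@H](O)C2 | intermediate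
12 | 3-phenylpropanoyl chloride | O=C(Cl)CCc1ccccc1 | starting material
13 | N-methoxy-N-methyl-3-phenylpropanamide | CON(C)C(=O)CCc1ccccc1 | intermediate
14 | lithium (3S)-8-lithio-5,7-bis(methoxymethoxy)-2,2,6-trimethylchroman-3-olate | Cc1c(OCOC)c2c(c([Li])c1OCOC)OC(C)(C)[C@@H](O[Li])C2 | intermediate
15 | 1-[(3S)-3-hydroxy-5,7-bis(methoxymethoxy)-2,2,6-trimethylchroman-8-yl]-3-phenylpropan-1-one | Cc1c(OCOC)c2c(c(C(=O)CCc3ccccc3)c1OCOC)OC(C)(C)[C@@H](O)C2 | intermediate
16 | 1-[(3S)-3,5,7-trihydroxy-2,2,6-trimethylchroman-8-yl]-3-phenylpropan-1-one | Cc1c(O)c2c(c(C(=O)CCc3ccccc3)c1O)OC(C)(C)[C@@H](O)C2 | target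

Total step count: 10
Longest linear sequence: 9 (steps 1–7, 9 and 10; step 8 is a one-step side branch)

Steps most likely to fail

Step 6 (bears the label "Proposed new method:"). Three processes may defeat it:
- poor facial selectivity at C3, because the alkene has no strong second contact with the catalyst;
- loss of boron from the β-boryl cation (ipso substitution to a prenyl side chain) or acid-induced ring-opening elimination of the β-aryloxy boronate;
- oligomerisation of the quinone methide, or acetal exchange of an ortho MOM group with the benzylic hydroxyl.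

The fallback uses known chemistry, sets out from 4 and comes back to the route at 11. Phenol 4 is condensed with 3-methylbut-2-enal (ethylenediammonium diacetate, xylene, reflux; condensation followed by oxa-6π electrocyclisation) to give 5,7-bis(methoxymethoxy)-2,2,6-trimethyl-2H-chromene F1. Jacobsen–Katsuki epoxidation with (S,S)-N,N'-bis(3,5-di-tert-butylsalicylidene)-1,2-cyclohexanediaminomanganese chloride, mCPBA and N-methylmorpholine N-oxide at −78 °C should, by analogy with other 2,2-dimethylchromenes, give (3S,4S)-3,4-epoxy-5,7-bis(methoxymethoxy)-2,2,6-trimethylchroman F2. This acid-sensitive epoxide is not purified but reduced with LiAlH4 in THF, hydride entering at the benzylic C4 and the C3–O bond staying intact, to give (3S)-5,7-bis(methoxymethoxy)-2,2,6-trimethylchroman-3-ol F3. NBS in MeCN then brominates the only free ring position (C8) and gives 11.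

Step 9. Proton transfer from the α-CH2 of the amide to the hindered, doubly ortho-oxygenated aryllithium (enolisation instead of addition) or lateral metalation of the C6 methyl on warming would return debrominated material. The fallback replaces the aryl-metal addition by electrophilic acylation of the free phenol; it sets out from 11 and reaches 16 directly. Methanolic HCl (40 °C) removes the MOM groups and gives (3S)-8-bromo-2,2,6-trimethylchroman-3,5,7-triol F4. Hydrodebromination (H2, Pd/C, NaOAc, MeOH) gives (3S)-2,2,6-trimethylchroman-3,5,7-triol F5. A Houben–Hoesch reaction with 3-phenylpropanenitrile (ZnCl2, HCl gas, Et2O, 0 °C) should then acylate C8, the only free ring carbon, to give 1-[(3S)-3,5,7-trihydroxy-2,2,6-trimethylchroman-8-yl]-3-phenylpropan-1-iminium chloride F6, which warm water hydrolyses to 16. Any ester formed at the C3 hydroxyl by a competing Pinner reaction would be cleaved with aqueous NaOH before isolation.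

Step 5. Premature loss of the benzylic oxygen through the quinone methide with capture of hydride (over-reduction to the methyl compound), or self-condensation of the o-hydroxybenzyl alcohol on concentration. The fallback builds the hydroxymethyl group at the alcohol oxidation level and keeps it masked; it sets out from 4 and comes back at 7. Phenylboronic acid-templated ortho-hydroxymethylation of 4 (PhB(OH)2, paraformaldehyde, cat. propionic acid, toluene, reflux with water removal) gives 5,7-bis(methoxymethoxy)-6-methyl-2-phenyl-4H-1,3,2-benzodioxaborinine F7, in which the phenol is tied up so that only one ortho position reacts. NBS brominates the remaining ring position to give 8-bromo-5,7-bis(methoxymethoxy)-6-methyl-2-phenyl-4H-1,3,2-benzodioxaborinine F8. Transesterification with 2,2-dimethylpropane-1,3-diol just before the key step releases 7.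

Further compounds
F1 | step 6 | 5,7-bis(methoxymethoxy)-2,2,6-trimethyl-2H-chromene | Cc1c(OCOC)c2c(cc1OCOC)OC(C)(C)C=C2
F2 | step 6 | (3S,4S)-3,4-epoxy-5,7-bis(methoxymethoxy)-2,2,6-trimethylchroman | Cc1c(OCOC)c2c(cc1OCOC)OC(C)(C)[C@H]1O[C@H]12
F3 | step 6 | (3S)-5,7-bis(methoxymethoxy)-2,2,6-trimethylchroman-3-ol | Cc1c(OCOC)c2c(cc1OCOC)OC(C)(C)[C@@H](O)C2
F4 | step 9 | (3S)-8-bromo-2,2,6-trimethylchroman-3,5,7-triol | Cc1c(O)c2c(c(Br)c1O)OC(C)(C)[C@@H](O)C2
F5 | step 9 | (3S)-2,2,6-trimethylchroman-3,5,7-triol | Cc1c(O)c2c(cc1O)OC(C)(C)[C@@H](O)C2
F6 | step 9 | 1-[(3S)-3,5,7-trihydroxy-2,2,6-trimethylchroman-8-yl]-3-phenylpropan-1-iminium chloride | Cc1c(O)c2c(c(C(=[NH2+])CCc3ccccc3)c1O)OC(C)(C)[C@@H](O)C2.[Cl-]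
F7 | step 5 | 5,7-bis(methoxymethoxy)-6-methyl-2-phenyl-4H-1,3,2-benzodioxaborinine | COCOc1cc2OB(c3ccccc3)OCc2c(OCOC)c1C
F8 | step 5 | 8-bromo-5,7-bis(methoxymethoxy)-6-methyl-2-phenyl-4H-1,3,2-benzodioxaborinine | COCOc1c(Br)c2OB(c3ccccc3)OCc2c(OCOC)c1C
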